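The bond between C2 of the tetrahydrofuran and its aryl ring is the disconnection on which the route rests. On that ring the C3 hydroxymethyl group and the hydroxyl of the C4 side chain are cis and 1,4-related, so they can be held as a γ-lactone with the C3 carbinol carbon at the carboxyl level. This temporary ring makes C2=C3 of a bicyclic 2,3-dihydrofuran a β-alkoxy acrylate. The precursor is thus a flat 3-aryl-3a,4-dihydrofuro[3,4-c]furan-1-one; rhodium-catalysed conjugate addition of an arylboronate joins the fragments at C2 and sets C2 and C3 in one operation. Hydride opening of the lactone then reveals both hydroxyls.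

Key step: step 6

Remark: ring atoms are numbered O1, C2 (aryl), C3 (hydroxymethyl), C4 (carbinol side chain), C5 in the tetrahydrofuran, and C1 (carbonyl), O2, C3, C3a, C4, O5, C6, C6a in the furo[3,4-c]furan intermediates; vanillin pivalate is made in step 2 so that every starting material is a catalogue compound.

Step 1
Reactants: 1 (R)-4-benzyl-1,3-oxazolidin-2-one; 2 methyl 4-chloro-4-oxobutanoate
Product: 3 methyl 4-[(4R)-4-benzyl-2-oxo-1,3-oxazolidin-3-yl]-4-oxobutanoate
Conditions: n-BuLi, THF, −78 °C; then 2, −78 to 0 °C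
Reagents that add atoms: none
Why: N-acylation of the lithiated oxazolidinone by the acid chloride (standard auxiliary acylation) should leave the methyl ester untouched at low temperature; no stereocentre is formed.

Step 2
Reactants: 4 vanillin (4-hydroxy-3-methoxybenzaldehyde)
Product: 5 4-formyl-2-methoxyphenyl pivalate
Conditions: t-BuCOCl, Et3N, DMAP (cat.), CH2Cl2, 0 to 23 °C
Reagents that add atoms: pivaloyl chloride, CC(C)(C)C(Cl)=O
Why: O-acylation of the phenol gives a hindered, non-enolisable, electron-withdrawing ester that should survive steps 3 to 6, keep the later benzylic lactone from ionising, and fall off in the final hydride step.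

Step 3
Reactants: 3 methyl 4-[(4R)-4-benzyl-2-oxo-1,3-oxazolidin-3-yl]-4-oxobutanoate; 5 4-formyl-2-methoxyphenyl pivalate
Product: 7 4-[(2R,3R)-3-{[(4R)-4-benzyl-2-oxo-1,3-oxazolidin-3-yl]carbonyl}-5-oxotetrahydrofuran-2-yl]-2-methoxyphenyl pivalate, via syn-aldol adduct 6 (not isolated)
Conditions: n-Bu2BOTf, i-Pr2NEt, CH2Cl2, −78 to 0 °C; 5, −78 to 0 °C; pH 7 buffer, MeOH, H2O2, 0 °C; then PPTS (cat.), PhMe, 40 °C
Reagents that add atoms: none
Why: Evans syn-aldol reaction, in which the (Z)-boron enolate of the imide reacts through a Zimmerman–Traxler chair on the face away from the benzyl group of the (R)-auxiliary and so sets the (3R,4R) pair of 6 (the future C4 and carbinol centres); acid-catalysed lactonisation of the benzylic hydroxyl onto the methyl ester then gives the trans γ-lactone without touching either centre.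

Step 4
Reactants: 7 4-[(2R,3R)-3-{[(4R)-4-benzyl-2-oxo-1,3-oxazolidin-3-yl]carbonyl}-5-oxotetrahydrofuran-2-yl]-2-methoxyphenyl pivalate
Product: 8 4-[(2R,3S)-3-(hydroxymethyl)-5-oxotetrahydrofuran-2-yl]-2-methoxyphenyl pivalate
Conditions: NaBH4, THF/H2O (4:1), 0 °C
Reagents that add atoms: none
Why: Reductive removal of the auxiliary (borohydride reduction of the activated N-acyl oxazolidinone to the primary alcohol) should be faster at 0 °C than attack on the γ-lactone or the hindered aryl pivalate, and no stereocentre is involved.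

Step 5
Reactants: 8 4-[(2R,3S)-3-(hydroxymethyl)-5-oxotetrahydrofuran-2-yl]-2-methoxyphenyl pivalate
Product: 10 4-[(3R,3aS)-1-oxo-3a,4-dihydro-1H,3H-furo[3,4-c]furan-3-yl]-2-methoxyphenyl pivalate, via hydroxymethylidene lactone 9 (not isolated)
Conditions: LiN(SiMe3)2 (2.2 equiv), THF, −78 °C; HCO2CH2CF3, −78 to 0 °C; AcOH; then PPTS (cat.), 4 Å MS, PhMe, 50 °C
Reagents that add atoms: 2,2,2-trifluoroethyl formate, O=COCC(F)(F)F
Why: Claisen C-formylation of the lactone enolate (generated beside the lithium alkoxide) gives the enolised α-formyl lactone 9, and acid-catalysed enol etherification by the only free hydroxyl (the primary one) then closes the dihydrofuran ring with loss of water; the lactone α-carbon becomes sp2, so only the two aldol-derived centres remain.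

Step 6
Reactants: 10 4-[(3R,3aS)-1-oxo-3a,4-dihydro-1H,3H-furo[3,4-c]furan-3-yl]-2-methoxyphenyl pivalate; 11 2-methoxy-4-(4,4,5,5-tetramethyl-1,3,2-dioxaborolan-2-yl)phenol
Product: 12 4-[(3R,3aS,6R,6aR)-6-(4-hydroxy-3-methoxyphenyl)-1-oxotetrahydro-1H,3H-furo[3,4-c]furan-3-yl]-2-methoxyphenyl pivalate
Conditions: 11 (2.5 equiv), [Rh(OH)(cod)]2 (3 mol %), degassed 1,4-dioxane/H2O (10:1), 60 °C
Reagents that add atoms: none
Why: Proposed new method: the arylboronate transmetalates to the hydroxo complex of monovalent rhodium, the aryl–rhodium species inserts the C6=C6a double bond of 10 with the aryl going to C6 (β to the lactone carbonyl, α to O5), and water protonates the resulting oxa-π-allyl rhodium enolate at C6a, which regenerates the hydroxo complex. The closest known reaction type is the Hayashi–Miyaura 1,4-addition of arylboron reagents to unsaturated lactones and to β-oxygen- or β-nitrogen-substituted enones such as chromones and dihydropyridones; a cyclic β-alkoxy acrylate of this kind has not been used, hence the label. No ring is closed. The new C6 centre is set by the bicycle, since the aryl should enter on the convex face (the side of H-3a, away from the fold of the lactone ring), and the C6a centre is set by protonation, which can only give the cis-fused bicyclo[3.3.0] system, so the aryl ends trans to the lactone carbonyl carbon (6R,6aR). The step needs 1,4-addition without ring opening or β-hydride loss: the carbonyl is a vinylogous carbonate that resists 1,2-attack, the C6–O5 bond lies near the plane of the enolate inside the rigid bicycle so that β-alkoxide elimination has poor orbital overlap, and water should trap the enolate faster than β-hydride elimination toward C3a. The neutral medium should leave the pivalate and the benzylic lactone untouched, and the free phenol of 11 needs no protection.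

Step 7
Reactants: 12 4-[(3R,3aS,6R,6aR)-6-(4-hydroxy-3-methoxyphenyl)-1-oxotetrahydro-1H,3H-furo[3,4-c]furan-3-yl]-2-methoxyphenyl pivalate
Product: 13 [(2R,3S,4S)-2-(4-hydroxy-3-methoxyphenyl)-4-[(R)-hydroxy(4-hydroxy-3-methoxyphenyl)methyl]tetrahydrofuran-3-yl]methanol
Conditions: LiAlH4, THF, −20 to 0 °C (12 added to the hydride); then H2O, aq NaOH
Reagents that add atoms: none
Why: LiAlH4 reduction of the γ-lactone to the 1,4-diol also cleaves the aryl pivalate (ester reduction); no bond to a stereocentre is broken, so all four centres are retained, and the non-acidic work-up avoids acid-induced closure of the benzylic alcohol onto the primary one.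

Compound list
1 | (R)-4-benzyl-1,3-oxazolidin-2-one | O=C1N[C@H](Cc2ccccc2)CO1 | starting material
2 | methyl 4-chloro-4-oxobutanoate | COC(=O)CCC(Cl)=O | starting material
3 | methyl 4-[(4R)-4-benzyl-2-oxo-1,3-oxazolidin-3-yl]-4-oxobutanoate | COC(=O)CCC(=O)N1[C@H](Cc2ccccc2)COC1=O | intermediate
4 | vanillin (4-hydroxy-3-methoxybenzaldehyde) | COc1cc(C=O)ccc1O | starting material
5 | 4-formyl-2-methoxyphenyl pivalate | COc1cc(C=O)ccc1OC(=O)C(C)(C)C | intermediate
6 | methyl (3R,4R)-3-{[(4R)-4-benzyl-2-oxo-1,3-oxazolidin-3-yl]carbonyl}-4-hydroxy-4-[3-methoxy-4-(pivaloyloxy)phenyl]butanoate (syn-aldol adduct) | COC(=O)C[C@H]([C@@H](O)c1ccc(OC(=O)C(C)(C)C)c(OC)c1)C(=O)N1[C@H](Cc2ccccc2)COC1=O | intermediate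
7 | 4-[(2R,3R)-3-{[(4R)-4-benzyl-2-oxo-1,3-oxazolidin-3-yl]carbonyl}-5-oxotetrahydrofuran-2-yl]-2-methoxyphenyl pivalate (trans lactone) | COc1cc(ccc1OC(=O)C(C)(C)C)[C@@H]1OC(=O)C[C@H]1C(=O)N1[C@H](Cc2ccccc2)COC1=O | intermediate
8 | 4-[(2R,3S)-3-(hydroxymethyl)-5-oxotetrahydrofuran-2-yl]-2-methoxyphenyl pivalate | COc1cc(ccc1OC(=O)C(C)(C)C)[C@@H]1OC(=O)C[C@H]1CO | intermediate
9 | 4-[(2R,3S)-3-(hydroxymethyl)-4-(hydroxymethylidene)-5-oxotetrahydrofuran-2-yl]-2-methoxyphenyl pivalate (enol of the α-formyl lactone, alkene geometry not fixed) | COc1cc(ccc1OC(=O)C(C)(C)C)[C@@H]1OC(=O)C(=CO)[C@H]1CO | intermediate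
10 | 4-[(3R,3aS)-1-oxo-3a,4-dihydro-1H,3H-furo[3,4-c]furan-3-yl]-2-methoxyphenyl pivalate (γ-lactone fused to a 2,3-dihydrofuran, C6=C6a enol ether) | COc1cc(ccc1OC(=O)C(C)(C)C)[C@@H]1OC(=O)C2=COC[C@@H]12 | intermediate
11 | 2-methoxy-4-(4,4,5,5-tetramethyl-1,3,2-dioxaborolan-2-yl)phenol | COc1cc(ccc1O)B1OC(C)(C)C(C)(C)O1 | starting material
12 | 4-[(3R,3aS,6R,6aR)-6-(4-hydroxy-3-methoxyphenyl)-1-oxotetrahydro-1H,3H-furo[3,4-c]furan-3-yl]-2-methoxyphenyl pivalate (cis-fused, both aryl groups exo) | COc1cc(ccc1OC(=O)C(C)(C)C)[C@@H]1OC(=O)[C@H]2[C@H](c3ccc(O)c(OC)c3)OC[C@@H]12 | intermediate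
13 | [(2R,3S,4S)-2-(4-hydroxy-3-methoxyphenyl)-4-[(R)-hydroxy(4-hydroxy-3-methoxyphenyl)methyl]tetrahydrofuran-3-yl]methanol | COc1cc([C@H](O)[C@@H]2CO[C@@H](c3ccc(O)c(OC)c3)[C@@H]2CO)ccc1O | target

Total steps: 7. Longest linear sequence: 6 (steps 1, 3, 4, 5, 6, 7; step 2 is a one-step side branch).

Steps most likely to fail

Step 6 (bears the label). The aryl–rhodium species may insert the electron-rich, trisubstituted enol-ether double bond too slowly, so that protodeboronation consumes the boronate. The rhodium enolate may also lose a β-hydride toward C3a instead of being protonated, or the aryl may enter with poor facial selectivity. The fallback uses known chemistry, sets out from 8 and comes back at 13; it brings in the aryl by decarboxylative radical arylation. Alcohol 8 is C-acylated at the lactone α-carbon with di-tert-butyl oxalate (LiN(SiMe3)2, THF, −78 °C) to the enolised α-(tert-butoxyoxalyl) lactone F1. Acid-catalysed cyclodehydration (PPTS, 4 Å MS, PhMe) gives the bicyclic enol-ether ester F2, and hydrogenation of its tetrasubstituted double bond from the convex face (H2, Rh/Al2O3, EtOAc) gives the saturated cis-fused ester F3. CF3CO2H in CH2Cl2 frees the tetrahydrofuran-2-carboxylic acid F4. F4 is coupled with 4-bromo-2-methoxyphenyl pivalate F5 (from commercial 4-bromo-2-methoxyphenol and pivaloyl chloride) under nickel/photoredox decarboxylative arylation conditions (Ir[dF(CF3)ppy]2(dtbbpy)PF6, NiCl2(dme), 4,4'-di-tert-butyl-2,2'-bipyridine, Cs2CO3, DMF, blue light). The α-oxy radical at C6 should be arylated on the convex face to give the bis-pivalate lactone F6, and LiAlH4 as in step 7 then gives 13.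

Step 5. In the dianion the lactone acyl group may migrate to the neighbouring lithium alkoxide before C-formylation, which would let the ring close through the benzylic oxygen; loss of water may also stall. The fallback sets out from 8 and comes back at 10; it attaches the ring oxygen to the new carbon before the C–C bond is made. Alcohol 8 is O-formylated (HCO2H, N,N'-dicyclohexylcarbodiimide, DMAP, CH2Cl2) to the formate ester F7. LiN(SiMe3)2 (THF, −78 °C) then effects an intramolecular Claisen condensation of the lactone enolate onto the formate carbonyl, which gives after quench the cis-fused lactol F8. The PPTS treatment of step 5 dehydrates F8 to 10.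

Step 4. Hydride may attack the γ-lactone or the aryl pivalate alongside the imide, or the freed alcohol may take over the lactone acyl group in the basic aqueous medium. The fallback sets out from 7 and comes back at 10; it reverses the order so that the lactone is masked while the auxiliary is removed. Lactone 7 is C-formylated first (LiN(SiMe3)2, 1.1 equiv, THF, −78 °C; HCO2CH2CF3; the hindered imide α-hydrogen should not be removed) to the hydroxymethylidene lactone imide F9. NaBH4 (THF/H2O, 0 °C) then reduces only the imide, because the lactone is present as the enolate of its formyl derivative, and gives 9, which closes to 10 under the acid conditions of step 5.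

Further compounds
F1 | step 6 | 4-[(2R,3S)-4-(2-tert-butoxy-1-hydroxy-2-oxoethylidene)-3-(hydroxymethyl)-5-oxotetrahydrofuran-2-yl]-2-methoxyphenyl pivalate (enol form, alkene geometry not fixed) | COc1cc(ccc1OC(=O)C(C)(C)C)[C@@H]1OC(=O)C(=C(O)C(=O)OC(C)(C)C)[C@H]1CO
F2 | step 6 | tert-butyl (3R,3aS)-3-[3-methoxy-4-(pivaloyloxy)phenyl]-1-oxo-3a,4-dihydro-1H,3H-furo[3,4-c]furan-6-carboxylate | COc1cc(ccc1OC(=O)C(C)(C)C)[C@@H]1OC(=O)C2=C(OC[C@@H]12)C(=O)OC(C)(C)C
F3 | step 6 | tert-butyl (3R,3aS,6aR)-3-[3-methoxy-4-(pivaloyloxy)phenyl]-1-oxotetrahydro-1H,3H-furo[3,4-c]furan-6-carboxylate (C6 configuration not fixed) | COc1cc(ccc1OC(=O)C(C)(C)C)[C@@H]1OC(=O)[C@H]2C(OC[C@@H]12)C(=O)OC(C)(C)C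
F4 | step 6 | (3R,3aS,6aR)-3-[3-methoxy-4-(pivaloyloxy)phenyl]-1-oxotetrahydro-1H,3H-furo[3,4-c]furan-6-carboxylic acid (C6 configuration not fixed) | COc1cc(ccc1OC(=O)C(C)(C)C)[C@@H]1OC(=O)[C@H]2C(OC[C@@H]12)C(=O)O
F5 | step 6 | 4-bromo-2-methoxyphenyl pivalate | COc1cc(Br)ccc1OC(=O)C(C)(C)C
F6 | step 6 | 4-[(3R,3aS,6R,6aR)-6-[3-methoxy-4-(pivaloyloxy)phenyl]-1-oxotetrahydro-1H,3H-furo[3,4-c]furan-3-yl]-2-methoxyphenyl pivalate | COc1cc(ccc1OC(=O)C(C)(C)C)[C@@H]1OC(=O)[C@H]2[C@H](c3ccc(OC(=O)C(C)(C)C)c(OC)c3)OC[C@@H]12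
F7 | step 5 | {(2R,3S)-2-[3-methoxy-4-(pivaloyloxy)phenyl]-5-oxotetrahydrofuran-3-yl}methyl formate | COc1cc(ccc1OC(=O)C(C)(C)C)[C@@H]1OC(=O)C[C@H]1COC=O
F8 | step 5 | 4-[(3R,3aS,6aR)-6-hydroxy-1-oxotetrahydro-1H,3H-furo[3,4-c]furan-3-yl]-2-methoxyphenyl pivalate (lactol, C6 configuration not fixed) | COc1cc(ccc1OC(=O)C(C)(C)C)[C@@H]1OC(=O)[C@H]2C(O)OC[C@@H]12
F9 | step 4 | 4-[(2R,3R)-3-{[(4R)-4-benzyl-2-oxo-1,3-oxazolidin-3-yl]carbonyl}-4-(hydroxymethylidene)-5-oxotetrahydrofuran-2-yl]-2-methoxyphenyl pivalate (alkene geometry not fixed) | COc1cc(ccc1OC(=O)C(C)(C)C)[C@@H]1OC(=O)C(=CO)[C@H]1C(=O)N1[C@H](Cc2ccccc2)COC1=O
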